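**Retrosynthetic overview**
1. 9 ⇒ 7 + 8: cut the C2–O(aryl) bond. The last step exchanges the 2-SMe group for 4-hydroxyphenoxide, driven by copper.
2. 7 ⇒ 3 + CS2 (4) + MeI: the pyranone ring (ring C) closes by O1–C2 bond formation inside ketene dithioacetal 6, and CS2 supplies C2.
3. 3 ⇒ 1 + 2: O-prenylation of the only non-chelated hydroxyl of phloroacetophenone.
4. Ring order: ring A (from 1) and ring B (from 8) are bought. Ring C is the only ring built (step 2), and no protecting groups are used.

Assumption: the target has no stereocentre and no stereogenic double bond (the prenyl alkene carries two identical methyl groups). It is therefore achiral and needs no enantiocontrol.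

**Step 1**
Reactants: 1 2,4,6-trihydroxyacetophenone (phloroacetophenone, dried); 2 1-bromo-3-methylbut-2-ene (prenyl bromide)
Product: 3 1-[2,6-dihydroxy-4-(3-methylbut-2-enyloxy)phenyl]ethanone
Conditions: 1 (1.2 equiv), 2 (1.0 equiv), K2CO3 (1.0 equiv), acetone, reflux, 6 h
Reagents that add atoms: none
Why: Williamson ether synthesis, in which the 4-OH is the most acidic and the only non-chelated hydroxyl, so one equivalent of weak base in an aprotic solvent alkylates it on oxygen while the 2- and 6-OH stay hydrogen-bonded to the ketone.

**Step 2**
Reactants: 3 1-[2,6-dihydroxy-4-(3-methylbut-2-enyloxy)phenyl]ethanone; 4 carbon disulfide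
Product: 7 5-hydroxy-2-(methylsulfanyl)-7-(3-methylbut-2-enyloxy)-4H-chromen-4-one, via oxodithioate salt 5 (not isolated), via ketene dithioacetal 6 (not isolated)
Conditions: LiN(SiMe3)2 (3.1 equiv), THF, −78 → −10 °C; CS2 (1.1 equiv), −78 → 0 °C; LiN(SiMe3)2 (1.1 equiv), 0 °C; MeI (2.0 equiv), 0 °C → rt; 50 °C, 2 h; cold 1 M HCl to pH 5
Reagents that add atoms: iodomethane, CI
Why: Claisen-type C-thioacylation of the polyanion enolate with CS2, double S-methylation of the soft ene-dithiolate (lithium phenoxides react far more slowly with MeI), then intramolecular oxa-Michael addition–elimination of an ortho-phenoxide on the α-oxoketene dithioacetal with loss of methanethiolate; the two ortho-hydroxyls are equivalent so only one chromone can form, and attack of the released thiolate at C2 is degenerate.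

**Step 3**
Reactants: 7 5-hydroxy-2-(methylsulfanyl)-7-(3-methylbut-2-enyloxy)-4H-chromen-4-one; 8 hydroquinone (benzene-1,4-diol)
Product: 9 5-hydroxy-2-(4-hydroxyphenoxy)-7-(3-methylbut-2-enyloxy)-4H-chromen-4-one (target)
Conditions: 8 (4 equiv), Cu(O2CC4H3S) (copper thiophene-2-carboxylate, CuTC, 1.5 equiv), Cs2CO3 (1.2 equiv), 4 Å sieves, degassed DMF, Ar, 50 °C, 6–12 h; aq. NH4Cl work-up, with excess 8 washed out by water
Reagents that add atoms: none
Why: Proposed new method: a thiophile-driven thioether-to-aryl-ether exchange at chromone C2, in which monovalent copper binds the methylsulfanyl sulfur of the vinylogous thiocarbonate 7 (raising the electrophilicity of C2 and making MeS a leaving group), the caesium mono-aryloxide of 8 adds to C2 in an oxa-Michael sense, and the enolate collapses with irreversible precipitation of CuSMe, removing the thiolate that would otherwise reverse the exchange; the closest known reaction types are the Liebeskind–Srogl activation of thioethers by copper carboxylates (so far a palladium-assisted carbon–carbon coupling) and the addition–elimination of aryloxides on 2-sulfinyl- or 2-sulfonylchromones; no oxidant is present, so the prenyl alkene and hydroquinone survive (hydroquinone tolerates monovalent copper and carbonate under argon, as in Ullmann ether syntheses), the chelated 5-OH is less acidic than 8 and stays protonated, and excess 8 together with reversible aryloxide exchange at C2 suppresses the bis-chromonyl ether.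

**Compound list**
1 | 2,4,6-trihydroxyacetophenone (phloroacetophenone) | CC(=O)c1c(O)cc(O)cc1O | starting material
2 | 1-bromo-3-methylbut-2-ene (prenyl bromide) | CC(C)=CCBr | starting material
3 | 1-[2,6-dihydroxy-4-(3-methylbut-2-enyloxy)phenyl]ethanone | CC(=O)c1c(O)cc(OCC=C(C)C)cc1O | intermediate
4 | carbon disulfide | S=C=S | starting material
5 | 3-[2,6-dihydroxy-4-(3-methylbut-2-enyloxy)phenyl]-3-oxopropanedithioic acid (in the flask as its lithium ene-dithiolate bis-phenoxide, drawn neutral) | SC(=S)CC(=O)c1c(O)cc(OCC=C(C)C)cc1O | intermediate
6 | 1-[2,6-dihydroxy-4-(3-methylbut-2-enyloxy)phenyl]-3,3-bis(methylsulfanyl)prop-2-en-1-one (in the flask as its lithium bis-phenoxide, drawn neutral) | CSC(SC)=CC(=O)c1c(O)cc(OCC=C(C)C)cc1O | intermediate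
7 | 5-hydroxy-2-(methylsulfanyl)-7-(3-methylbut-2-enyloxy)-4H-chromen-4-one | CSc1cc(=O)c2c(O)cc(OCC=C(C)C)cc2o1 | intermediate
8 | hydroquinone (benzene-1,4-diol) | Oc1ccc(O)cc1 | starting material
9 | 5-hydroxy-2-(4-hydroxyphenoxy)-7-(3-methylbut-2-enyloxy)-4H-chromen-4-one (achiral) | CC(C)=CCOc1cc(O)c2c(=O)cc(Oc3ccc(O)cc3)oc2c1 | target

**Total step count:** 3. **Longest linear sequence:** 3 (1 → 3 → 7 → 9).

**Steps most likely to fail, with fallbacks**

**Step 3 (the proposed new step).** The risks are sluggish exchange, copper being tied up by the 5-OH/4-C=O chelate, and double arylation of 8. The fallback sets out from 7 and comes back at 9, and it replaces metal activation of sulfur by oxidative activation, all known chemistry.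
- Compound 7 is oxidised with KHSO5 (as Oxone, 2KHSO5·KHSO4·K2SO4) in THF/MeOH/H2O at 0 °C. This sulfide-to-sulfone oxidation leaves isolated trisubstituted alkenes untouched, unlike a peracid. It gives 5-hydroxy-2-(methylsulfonyl)-7-(3-methylbut-2-enyloxy)-4H-chromen-4-one F1.
- The sulfone is then stirred with 8 (4 equiv) and K2CO3 in DMF at room temperature under argon. This is the classical addition–elimination of an aryloxide on a 2-sulfonylchromone; it expels methanesulfinate and delivers 9.

**Step 2.** The risks are incomplete formation of the polyanion, O-methylation, and slow ring closure of 6. The fallback sets out from 3 and comes back at 7, and it reverses the order of events by cyclising first and methylating afterwards.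
- Compound 3 is treated with KOtBu (4.5 equiv) and CS2 in THF at 0 °C → rt to give the potassium salt of 5.
- Cold dilute H2SO4 liberates the dithioacid, which condenses with the ortho-phenol and loses hydrogen sulfide. This gives the crystalline, isolable 4,5-dihydroxy-7-(3-methylbut-2-enyloxy)-2H-chromene-2-thione F2.
- MeI (1.05 equiv) with K2CO3 (1.0 equiv) in acetone at room temperature then alkylates only the soft thione sulfur and gives 7.

**Step 1.** The risks are C-prenylation and over-alkylation of the ambident phloroglucinol-type phenoxide. The fallback sets out from 1 and comes back at 3, and it activates the alcohol instead of the phenol.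
- It is a Mitsunobu etherification of 1 with 3-methylbut-2-en-1-ol (1.0 equiv), PPh3 and diisopropyl azodicarboxylate in THF at 0 °C → rt.
- Only the most acidic, non-chelated 4-OH is engaged. No free phenoxide is present, so ring carbon alkylation is shut off.
- This fallback makes no compound outside the list (entry F0).

**Further compounds**
F1 | step 3 | 5-hydroxy-2-(methylsulfonyl)-7-(3-methylbut-2-enyloxy)-4H-chromen-4-one | CS(=O)(=O)c1cc(=O)c2c(O)cc(OCC=C(C)C)cc2o1
F2 | step 2 | 4,5-dihydroxy-7-(3-methylbut-2-enyloxy)-2H-chromene-2-thione | Oc1cc(=S)oc2cc(OCC=C(C)C)cc(O)c12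
F0 | step 1 | none | none
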